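**Plan**
- Retrosynthesis: cut the C10 angelate (Mitsunobu inversion) and the C6 veratrate, then the C8=C9 double bond, then rejoin C6–C10 in thought to a cyclobutane, which is cut at C5–C6 and C1–C10 into 3-methylcyclopent-2-enone and a 1,2-bis(silyloxy)cyclopentene.
- Enabling feature: in the seven-membered ring both carbons next to the ring-fusion bond C1–C5 (C6 and C10) carry oxygen, and C8 lies on a local mirror plane. C6–C7–C8–C9–C10 can therefore come from a symmetric enediol ether whose C=C adds across the C1=C5 enone bond of ring B and is later the one cyclobutane bond that is cut again.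
- Forward order: ring B is bought; the photocycloaddition builds the four-membered ring C1–C5–C6–C10 on it; the C4 carbinol is finished on the rigid tricycle; glycol cleavage of C6–C10 releases the seven-membered ring; C5 is epimerised to the trans fusion; the esters follow.
- Stereochemistry: C1 (absolute) from the chiral Lewis acid in the photocycloaddition; C4 from exo-face hydration; C5 by thermodynamic epimerisation next to the C6 ketone; C6 by hydride delivery from the C4 hydroxyl; C10 by α-face hydride addition, then SN2 inversion with angelate.

Key step: step 2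

Remark: daucane numbering is used throughout (C1 quaternary ring-fusion carbon with the angular methyl, C4 carbinol carbon with isopropyl, C5 ring-fusion CH, C6 veratrate carbon, C8=C9 alkene, C10 angelate carbon; β is the face of the angular methyl; target C1 S, C4 R, C5 S, C6 S, C10 R). Intermediates 4 to 14 are assumed to be carried as C8-methyl epimers (4 to 8 also as syn/anti cyclobutane isomers); these differences vanish in steps 6 and 11, and only the expected major isomer is drawn.

**Step 1**
Reactants: 1 dimethyl 3-methylglutarate
Product: 2 4-methyl-1,2-bis(trimethylsilyloxy)cyclopent-1-ene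
Conditions: Na (4.2 equiv), Me3SiCl (4.5 equiv), toluene, reflux
Reagents that add atoms: chlorotrimethylsilane, C[Si](C)(C)Cl
Why: Acyloin condensation under Rühlmann conditions: sodium reduces both ester groups to the cyclic enediolate, which Me3SiCl traps as the bis(silyl) enol ether (it also scavenges methoxide, so no Dieckmann product forms); no stereocenter is created because C8 lies on the mirror plane of 2.

**Step 2**
Reactants: 3 3-methylcyclopent-2-en-1-one; 2 4-methyl-1,2-bis(trimethylsilyloxy)cyclopent-1-ene
Product: 4 tricyclic photoadduct ketone (tricyclo[5.3.0.0(2,6)]decanone: cyclobutane C1–C5–C6–C10, ketone at C4, Me3SiO on C6 and C10, C5–H and C1–CH3 cis and β, the two five-membered rings anti across the cyclobutane)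
Conditions: hν (366 nm), enediol ether in fivefold excess, AlBr3 adduct of the oxazaborolidine from α,α-bis(3,5-dimethylphenyl)prolinol and 2,4,6-trifluorophenylboronic acid (50 mol %, prolinol antipode chosen to cover the enone face on which the angular methyl must end up), CH2Cl2, −75 °C
Reagents that add atoms: none
Why: Proposed new method: the closest known reaction types are the uncatalysed [2+2] photocycloaddition of cyclopentenones to 1,2-bis(silyloxy)cycloalkenes and the enantioselective [2+2] photocycloaddition of cyclohexenones to simple olefins under AlBr3-activated oxazaborolidines, and the step combines them on a cyclopentenone and an enediol bis(silyl ether). Mechanism: the Lewis acid binds the carbonyl oxygen of 3 and shifts its absorption to longer wavelength, so that at 366 nm only bound enone is excited; its triplet adds to the electron-rich double bond of 2 to give a 1,4-biradical that closes after spin inversion. The one ring closed here is the cyclobutane C1–C5–C6–C10, by stepwise intermolecular [2+2] (first C–C bond, then radical–radical collapse); the seven-membered ring is stored in it and is set free in step 6 when C6–C10 is cut. C1 and C5 come out cis because a trans-fused bicyclo[3.2.0]heptanone is too strained, and their absolute sense (angular methyl β) is set by the aryl group of the catalyst, which covers one face of the bound enone. C6, C10 and C8 are also stereogenic in 4, but C6 and C10 become carbonyl carbons in step 6 and C8 an alkene carbon in step 11, so syn/anti and C8-epimeric adducts converge. No regioselectivity is needed because the mirror plane of 2 through C8 makes C6 and C10 equivalent; chemoselectivity (cross-addition instead of enone dimerisation or Mukaiyama–Michael addition) rests on the excess of 2, the low temperature and the fully substituted enol ether carbons.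

**Step 3**
Reactants: 4 tricyclic photoadduct ketone
Product: 5 enol triflate (C3=C4, triflate on C4)
Conditions: KN(SiMe3)2, THF, −78 °C; then PhNTf2, −78 to 0 °C
Reagents that add atoms: N-phenylbis(trifluoromethanesulfonimide), O=S(=O)(N(c1ccccc1)S(=O)(=O)C(F)(F)F)C(F)(F)F
Why: Enol triflate formation: the hindered amide base removes a proton kinetically from the C3 methylene and not from the ring-fusion C5–H (an enolate there would put a trigonal carbon at the bicyclo[3.2.0] fusion), and PhNTf2 triflates the enolate oxygen; no stereocenter changes.

**Step 4**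
Reactants: 5 enol triflate
Product: 6 C4-isopropyl alkene (C3=C4)
Conditions: iPrZnBr (2 equiv), PdCl2(dppf) (5 mol %), THF, 25 to 50 °C
Reagents that add atoms: isopropylzinc bromide, CC(C)[Zn]Br
Why: Negishi cross-coupling of the alkenyl triflate with a secondary alkylzinc halide, in which the wide-bite-angle dppf ligand makes reductive elimination faster than β-hydride elimination so that the branched isopropyl group is transferred; no stereocenter is set.

**Step 5**
Reactants: 6 C4-isopropyl alkene
Product: 7 tertiary alcohol (4β-OH, 4α-isopropyl; cyclobutane and silyl ethers intact)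
Conditions: Co(acac)2 (20 mol %), PhSiH3 (2 equiv), O2 (1 atm), THF, 25 °C
Reagents that add atoms: dioxygen, O=O
Why: Mukaiyama hydration (hydrogen-atom transfer from a cobalt hydride to C3, capture of the tertiary C4 radical by O2, reduction of the peroxide by the silane) gives the Markovnikov tertiary alcohol, and O2 should approach from the convex exo face of the bicyclo[3.2.0] unit (the face of C5–H and the angular methyl, away from the substituted cyclobutane), which puts the hydroxyl β and the isopropyl group α.

**Step 6**
Reactants: 7 tertiary alcohol
Product: 9 cis-fused 4β-hydroxydaucane-6,10-dione (C5–H β), via cyclobutane triol 8 (not isolated)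
Conditions: Bu4NF, THF, 0 °C; then Pb(OAc)4, CH2Cl2, −20 °C
Reagents that add atoms: none
Why: Fluoride removes both silyl groups and Pb(OAc)4 then cuts the cis-1,2-diol through its cyclic lead diester (Criegee glycol cleavage), the strain of the cyclobutane driving the opening of C6–C10 to the seven-membered 6,10-dione; C6 and C10 lose their stereocenters and C1, C4 and C5 are untouched.

**Step 7**
Reactants: 9 cis-fused 4β-hydroxydaucane-6,10-dione
Product: 10 trans-fused 4β-hydroxydaucane-6,10-dione (C5–H α)
Conditions: DBU (0.3 equiv), CH2Cl2, 25 °C
Reagents that add atoms: none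
Why: Base-mediated epimerisation under thermodynamic control through the C5–C6 enolate: it takes C6 off the face of the isopropyl group and onto the face of the C4 hydroxyl (hydrogen bond to the C6 carbonyl) and turns the cis-hydroazulene into the trans-fused one with C5–H α, while the weak amidine base at room temperature should leave the β-hydroxy ketone free of retro-aldol cleavage and dehydration.

**Step 8**
Reactants: 10 trans-fused 4β-hydroxydaucane-6,10-dione
Product: 11 4β,6α-dihydroxydaucan-10-one
Conditions: Me4NBH(OAc)3 (5 equiv), MeCN/AcOH 1:1, −30 °C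
Reagents that add atoms: none
Why: Evans–Saksena hydroxyl-directed reduction: the C4 hydroxyl exchanges onto boron and delivers hydride through a six-membered transition state to the β face of the C6 carbonyl, the only face the C4–O arm can reach in the trans-fused frame, giving the 6α-alcohol, while the C10 ketone has no directing hydroxyl within reach and is not reduced by the acetoxyborohydride.

**Step 9**
Reactants: 11 4β,6α-dihydroxydaucan-10-one; 12 3,4-dimethoxybenzoyl chloride
Product: 13 4β-hydroxy-6α-veratroyloxydaucan-10-one
Conditions: Et3N, DMAP (0.2 equiv), CH2Cl2, 40 °C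
Reagents that add atoms: none
Why: DMAP-catalysed acylation (nucleophilic catalysis through the acylpyridinium salt) of the secondary 6α-hydroxyl, the tertiary C4 hydroxyl being too hindered to react; no stereocenter is touched.

**Step 10**
Reactants: 13 4β-hydroxy-6α-veratroyloxydaucan-10-one
Product: 14 bis(trimethylsilyl) derivative (silyl enol ether C9=C10, silyl ether at C4–O)
Conditions: Me3SiOTf (2.5 equiv), Et3N (4 equiv), CH2Cl2, 0 °C
Reagents that add atoms: trimethylsilyl trifluoromethanesulfonate, C[Si](C)(C)OS(=O)(=O)C(F)(F)F
Why: Soft enolisation and O-silylation: the C10 ketone can enolise only toward C9 because C1 is quaternary, so one silyl enol ether forms, the tertiary C4 hydroxyl is silylated at the same time, and the aryl ester has no α-hydrogen.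

**Step 11**
Reactants: 14 bis(trimethylsilyl) derivative
Product: 16 4β-hydroxy-6α-veratroyloxydauc-8-en-10-one, via silyl-protected enone 15 (not isolated)
Conditions: Pd(OAc)2 (1.1 equiv), MeCN, 25 °C; then 1 M HCl, THF, 0 °C
Reagents that add atoms: none
Why: Saegusa–Ito oxidation: the silyl enol ether is converted into a palladium enolate that loses the C8 hydrogen by β-hydride elimination (possible for either C8 epimer, since the metal can reach both faces of C9 through the oxygen-bound form) to give the C8=C9 enone, and dilute acid then removes the tertiary silyl ether; the C8 stereocenter disappears.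

**Step 12**
Reactants: 16 4β-hydroxy-6α-veratroyloxydauc-8-en-10-one
Product: 17 6α-veratroyloxydauc-8-ene-4β,10β-diol
Conditions: NaBH4, CeCl3·7H2O, MeOH, −40 °C
Reagents that add atoms: none
Why: Luche reduction: cerium-assisted 1,2-addition of hydride to the enone should occur on the α face, anti to the angular methyl on the neighbouring quaternary C1, to give the 10β-alcohol, which is the epimer required for the inversion in step 13; the ester is not reduced.

**Step 13**
Reactants: 17 6α-veratroyloxydauc-8-ene-4β,10β-diol; 18 angelic acid
Product: 19 10α-angeloyloxy-6α-veratroyloxydauc-8-en-4β-ol (target)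
Conditions: PPh3, DIAD, toluene, 0 to 25 °C
Reagents that add atoms: none
Why: Mitsunobu esterification: the 10β-hydroxyl is activated as its oxyphosphonium salt and displaced with inversion by angelate from the open α face to give the 10α-angelate, and because the acid reacts only as a carboxylate nucleophile and is never activated at its carbonyl group the Z double bond should not isomerise to the tiglate.

**Compound list**
1 | dimethyl 3-methylglutarate | COC(=O)CC(C)CC(=O)OC | starting material
2 | 4-methyl-1,2-bis(trimethylsilyloxy)cyclopent-1-ene | CC1CC(O[Si](C)(C)C)=C(O[Si](C)(C)C)C1 | intermediate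
3 | 3-methylcyclopent-2-en-1-one | CC1=CC(=O)CC1 | starting material
4 | tricyclic photoadduct ketone (cyclobutane C1–C5–C6–C10, C4 ketone, 6,10-bis(trimethylsilyloxy)) | C[Si](C)(C)O[C@]12C[C@H](C)C[C@@]1(O[Si](C)(C)C)[C@@H]3C(=O)CC[C@@]32C | intermediate
5 | enol triflate (C3=C4) | C[Si](C)(C)O[C@]12C[C@H](C)C[C@@]1(O[Si](C)(C)C)[C@@H]3C(OS(=O)(=O)C(F)(F)F)=CC[C@@]32C | intermediate
6 | C4-isopropyl alkene (C3=C4) | C[Si](C)(C)O[C@]12C[C@H](C)C[C@@]1(O[Si](C)(C)C)[C@@H]3C(C(C)C)=CC[C@@]32C | intermediate
7 | tertiary alcohol (4β-OH, 4α-isopropyl) | C[Si](C)(C)O[C@]12C[C@H](C)C[C@@]1(O[Si](C)(C)C)[C@@H]3[C@](O)(C(C)C)CC[C@@]32C | intermediate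
8 | cyclobutane triol (not isolated) | O[C@]12C[C@H](C)C[C@@]1(O)[C@@H]3[C@](O)(C(C)C)CC[C@@]32C | intermediate
9 | cis-fused 4β-hydroxydaucane-6,10-dione | O=C1C[C@H](C)CC(=O)[C@H]2[C@]1(C)CC[C@@]2(O)C(C)C | intermediate
10 | trans-fused 4β-hydroxydaucane-6,10-dione | O=C1C[C@H](C)CC(=O)[C@@H]2[C@]1(C)CC[C@@]2(O)C(C)C | intermediate
11 | 4β,6α-dihydroxydaucan-10-one | O=C1C[C@H](C)C[C@H](O)[C@@H]2[C@]1(C)CC[C@@]2(O)C(C)C | intermediate
12 | 3,4-dimethoxybenzoyl chloride | COc1ccc(C(=O)Cl)cc1OC | starting material
13 | 4β-hydroxy-6α-veratroyloxydaucan-10-one | O=C1C[C@H](C)C[C@H](OC(=O)c2ccc(OC)c(OC)c2)[C@@H]2[C@]1(C)CC[C@@]2(O)C(C)C | intermediate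
14 | bis(trimethylsilyl) derivative (C9=C10 silyl enol ether, C4 silyl ether) | C[Si](C)(C)OC1=C[C@H](C)C[C@H](OC(=O)c2ccc(OC)c(OC)c2)[C@@H]2[C@]1(C)CC[C@@]2(O[Si](C)(C)C)C(C)C | intermediate
15 | silyl-protected enone (not isolated) | O=C1C=C(C)C[C@H](OC(=O)c2ccc(OC)c(OC)c2)[C@@H]2[C@]1(C)CC[C@@]2(O[Si](C)(C)C)C(C)C | intermediate
16 | 4β-hydroxy-6α-veratroyloxydauc-8-en-10-one | O=C1C=C(C)C[C@H](OC(=O)c2ccc(OC)c(OC)c2)[C@@H]2[C@]1(C)CC[C@@]2(O)C(C)C | intermediate
17 | 6α-veratroyloxydauc-8-ene-4β,10β-diol | O[C@H]1C=C(C)C[C@H](OC(=O)c2ccc(OC)c(OC)c2)[C@@H]2[C@]1(C)CC[C@@]2(O)C(C)C | intermediate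
18 | angelic acid, (Z)-2-methylbut-2-enoic acid | C/C=C(/C)C(=O)O | starting material
19 | 10α-angeloyloxy-6α-veratroyloxydauc-8-en-4β-ol | C/C=C(/C)C(=O)O[C@@H]1C=C(C)C[C@H](OC(=O)c2ccc(OC)c(OC)c2)[C@@H]2[C@]1(C)CC[C@@]2(O)C(C)C | target

**Count and risks**
Total step count: 13. Longest linear sequence: 13 steps (1 to 19).

Steps most likely to fail:

1. Step 2 (proposed new method). The Lewis acid may cover the face of a five-membered enone too poorly, may strip silyl groups from 2, or conversion at 366 nm may stall. The fallback moves absolute control from the catalyst to the substrate with known chemistry; it sets out from 2 and comes back at 4. Commercial (R)-4-(tert-butyldimethylsilyloxy)cyclopent-2-en-1-one F1 is treated with Me2CuLi and Me3SiCl to give the trans-3-methyl silyl enol ether F2. Saegusa–Ito oxidation with Pd(OAc)2 gives (R)-4-(tert-butyldimethylsilyloxy)-3-methylcyclopent-2-en-1-one F3. Uncatalysed irradiation of F3 with 2 (λ above 300 nm, Pyrex) should let the alkene add anti to the silyloxy group on C2 and give the 2β-silyloxy photoadduct F4. DBU then eliminates the β-silyloxy group to the tricyclic enone F5, and hydrogenation (H2, Pd/C) gives 4.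

2. Step 5. The C4 radical is next to the cyclobutane, so β-scission of the C5–C6 bond toward the α-silyloxy radical may compete with oxygen capture, and oxygen may also be captured from the endo face. The fallback is polar; it sets out from 6 and comes back at 7. mCPBA with NaHCO3 should epoxidise C3=C4 from the exo face to the exo-epoxide F6, and LiEt3BH opens it at the secondary C3 to give 7.

3. Step 13. Displacement at the neopentylic C10 may be slow, so that ionisation of the allylic oxyphosphonium salt (loss of configuration, attack at C8) or elimination takes over. The fallback sets the configuration by reagent-controlled reduction and esterifies with retention; it sets out from 16 and comes back at 19. Corey–Bakshi–Shibata reduction (BH3·SMe2, the oxazaborolidine antipode that delivers hydride to the β face) gives the 10α-alcohol F7. Yamaguchi esterification with 18 (2,4,6-trichlorobenzoyl chloride, Et3N, toluene, no DMAP) then proceeds through the mixed anhydride F8 to 19.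

**Further compounds**
F1 | step 2 | (R)-4-(tert-butyldimethylsilyloxy)cyclopent-2-en-1-one | O=C1C=C[C@H](O[Si](C)(C)C(C)(C)C)C1
F2 | step 2 | trans-4-(tert-butyldimethylsilyloxy)-3-methyl-1-(trimethylsilyloxy)cyclopent-1-ene | C[Si](C)(C)OC1=C[C@@H](C)[C@H](O[Si](C)(C)C(C)(C)C)C1
F3 | step 2 | (R)-4-(tert-butyldimethylsilyloxy)-3-methylcyclopent-2-en-1-one | O=C1C=C(C)[C@H](O[Si](C)(C)C(C)(C)C)C1
F4 | step 2 | 2β-silyloxy photoadduct | C[Si](C)(C)O[C@]12C[C@H](C)C[C@@]1(O[Si](C)(C)C)[C@@H]3C(=O)C[C@@H](O[Si](C)(C)C(C)(C)C)[C@@]32C
F5 | step 2 | tricyclic enone (C2=C3, C4 ketone) | C[Si](C)(C)O[C@]12C[C@H](C)C[C@@]1(O[Si](C)(C)C)[C@@H]3C(=O)C=C[C@@]32C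
F6 | step 5 | exo-epoxide (3β,4β-epoxide) | C[Si](C)(C)O[C@]12C[C@H](C)C[C@@]1(O[Si](C)(C)C)[C@@H]3[C@@]4(C(C)C)O[C@H]4C[C@@]32C
F7 | step 13 | 6α-veratroyloxydauc-8-ene-4β,10α-diol | O[C@@H]1C=C(C)C[C@H](OC(=O)c2ccc(OC)c(OC)c2)[C@@H]2[C@]1(C)CC[C@@]2(O)C(C)C
F8 | step 13 | angelic 2,4,6-trichlorobenzoic anhydride | C/C=C(/C)C(=O)OC(=O)c1c(Cl)cc(Cl)cc1Cl
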